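Everything rests on disconnecting C8–C9 in ring B: aldehyde carbons C11 and C12 are 1,4-related across this bond, a succinate pattern that two enolate carbons of like polarity can form directly. In step 11 the bis-enolate of a ring-A diester is oxidised by CuCl2, which forges C8–C9, closes ring B and, after base equilibration, fixes C9. The precursor is a cyclohexane (ring A) with the C4 gem-dimethyl group, triethylsilyl ethers at the C1 and C5 oxygens, a methyl acetate arm on C10 and a methyl butanoate arm on C5, its three stereocentres being set by a catalyst-controlled ketone reduction and a tethered samarium Reformatsky closure.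

Key step: step 11

Remarks on the chemistry
- Atom labels C1–C12 are drimane labels, used also for the monocyclic intermediates; β is the face of the C10 methyl group, and "drimane" implies the natural trans-decalin absolute configuration.
- The 5α oxygen is cis to the C10 arm and would lactonise onto a C11 ester, so C11 is carried as the terminal carbon pair of an allyl group until the C5 oxygen is silylated.
- A nucleophile is expected to attack the C5 ketone from the α face, anti to the flanking axial methyl groups, which would give the wrong C5 epimer; the C5–C6 bond is therefore made through a tether from the 1β oxygen.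
- Compound 4 is racemic and only its (2S)-enantiomer is carried on; the other half of the material leaves the route in step 3.

Step 1
Reactants: 1 4,4-dimethylcyclohexane-1,3-dione
Product: 2 2,4,4-trimethylcyclohexane-1,3-dione
Conditions: MeI, K2CO3, acetone, 56 °C
Reagents that add atoms: iodomethane, CI
Why: C-alkylation of the potassium enolate of the cyclic 1,3-dione at C2, its most nucleophilic carbon, is the standard access to 2-alkyl-1,3-diones and creates no stereocentre.

Step 2
Reactants: 2 2,4,4-trimethylcyclohexane-1,3-dione; 3 allyl methyl carbonate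
Product: 4 rac-2-allyl-2,4,4-trimethylcyclohexane-1,3-dione
Conditions: Pd(PPh3)4 (2 mol %), THF, 25 °C
Reagents that add atoms: none
Why: Tsuji–Trost allylation, in which zerovalent palladium ionises the carbonate to a π-allyl complex and methoxide, the dione enolate attacks at carbon (any O-allyl product re-ionises) and the quaternary C10 is formed as a racemate.

Step 3
Reactants: 4 rac-2-allyl-2,4,4-trimethylcyclohexane-1,3-dione
Product: 5 (2S,3R)-2-allyl-3-hydroxy-2,6,6-trimethylcyclohexan-1-one
Conditions: (S)-2-methyl-CBS-oxazaborolidine (20 mol %), catecholborane, toluene, −78 °C; aq. NaOH; chromatography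
Reagents that add atoms: none
Why: Corey–Bakshi–Shibata reduction, in which only the C1 ketone (one CH2 neighbour) is accessible and the catalyst treats quaternary C10 as the large group, so both enantiomers of 4 should give (R)-C1; the (2S)-enantiomer yields 5 (hydroxyl cis to the C10 methyl) and the (2R)-enantiomer a diastereomer removed by chromatography.

Step 4
Reactants: 5 (2S,3R)-2-allyl-3-hydroxy-2,6,6-trimethylcyclohexan-1-one; 6 bromoacetyl bromide
Product: 7 (1R,2S)-2-allyl-2,4,4-trimethyl-3-oxocyclohexyl bromoacetate
Conditions: pyridine, CH2Cl2, 0 °C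
Reagents that add atoms: none
Why: O-acylation of the hindered secondary alcohol by the very reactive acyl bromide with pyridine as base installs the two-carbon tether without touching a stereocentre.

Step 5
Reactants: 7 (1R,2S)-2-allyl-2,4,4-trimethyl-3-oxocyclohexyl bromoacetate
Product: 9 9-allyl-5-hydroxy-6,6,9-trimethyl-2-oxabicyclo[3.3.1]nonan-3-one (δ-lactone bridge O1–C7(=O)–C6–C5 on the β face; 5α-OH; 10β-methyl; 10α-allyl), via diiodosamarium enolate 8 (not isolated)
Conditions: SmI2 (2.2 equiv), THF, −78 → 0 °C; aq. NH4Cl
Reagents that add atoms: none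
Why: SmI2-promoted intramolecular Reformatsky reaction of a β-(bromoacetoxy) ketone, in which two electrons turn the C–Br bond into a trivalent samarium enolate that is tied to the 1β oxygen and can reach C5 only from the β face, so C6 enters β and the new tertiary hydroxyl is 5α.

Step 6
Reactants: 9 the bridged δ-lactone
Product: 10 9-allyl-6,6,9-trimethyl-2-oxabicyclo[3.3.1]nonane-3,5-diol (lactol at C7; anomer mixture)
Conditions: i-Bu2AlH (2.5 equiv), CH2Cl2, −78 °C; aq. potassium sodium tartrate
Reagents that add atoms: none
Why: Partial hydride reduction of a δ-lactone stops at the aluminium hemiacetal at −78 °C (one equivalent is consumed by the tertiary hydroxyl) and gives the lactol with all stereocentres unchanged.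

Step 7
Reactants: 10 the lactol; 11 methyl (triphenylphosphoranylidene)acetate
Product: 12 methyl (E)-4-[(1R,2S,3R)-2-allyl-1,3-dihydroxy-2,6,6-trimethylcyclohexyl]but-2-enoate
Conditions: toluene, 90 °C
Reagents that add atoms: none
Why: Wittig olefination of the open hydroxy-aldehyde tautomer with the stabilised ylide gives the (E)-enoate under neutral conditions, adding C8 and C12 and freeing the C1 hydroxyl.

Step 8
Reactants: 12 the dihydroxy enoate
Product: 13 methyl (E)-4-[(1R,2S,3R)-2-allyl-2,6,6-trimethyl-1,3-bis(triethylsilyloxy)cyclohexyl]but-2-enoate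
Conditions: Et3SiOTf (3 equiv), 2,6-lutidine, CH2Cl2, −78 → 25 °C
Reagents that add atoms: triethylsilyl trifluoromethanesulfonate, CC[Si](CC)(CC)OS(=O)(=O)C(F)(F)F
Why: Silylation with a silyl triflate and a hindered pyridine base protects both the secondary C1 and the doubly neopentyl tertiary C5 hydroxyl, the latter before C11 is raised to the ester level.

Step 9
Reactants: 13 the bis(silyl ether) enoate
Product: 14 methyl 4-[(1R,2S,3R)-2-allyl-2,6,6-trimethyl-1,3-bis(triethylsilyloxy)cyclohexyl]butanoate
Conditions: Cu(OAc)2·H2O (5 mol %), 1,2-bis(diphenylphosphino)benzene (5 mol %), (EtO)2MeSiH, t-BuOH, toluene, 25 °C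
Reagents that add atoms: none
Why: Copper hydride conjugate reduction, in which the phosphine-ligated CuH adds hydride only to the β-carbon of the enoate and tert-butanol protonates the copper enolate, leaves the isolated allyl double bond and the silyl ethers untouched.

Step 10
Reactants: 14 the allyl butanoate
Product: 15 methyl 4-[(1R,2S,3R)-2-(2-methoxy-2-oxoethyl)-2,6,6-trimethyl-1,3-bis(triethylsilyloxy)cyclohexyl]butanoate
Conditions: O3, NaOH (2.5 M in MeOH), CH2Cl2, −78 °C
Reagents that add atoms: ozone, [O-][O+]=O; methanol, CO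
Why: Ozonolysis in methanolic NaOH cleaves the only remaining alkene and oxidises the C11 fragment directly to its methyl ester with loss of the terminal carbon, at a temperature at which the existing ester and the silyl ethers are stable.

Step 11
Reactants: 15 the ring-A diester
Product: 17 dimethyl 1β,5α-bis(triethylsilyloxy)drimane-11,12-dioate (8α/9β trans-diester; 8βH; 9αH), via dilithium bis-enolate 16 (not isolated)
Conditions: i-Pr2NLi (2.3 equiv), THF (0.01 M), −78 °C; CuCl2 (2.3 equiv), DMF, −78 → 0 °C; then NaOMe, MeOH, 25 °C
Reagents that add atoms: none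
Why: The amide base removes one proton at C8 and one at C9, the only ester α-positions, and divalent copper oxidises one lithium enolate to an α-ester radical that adds to the second enolate, the resulting radical anion giving up a further electron to a second CuCl2. The closest known reaction type is the intramolecular oxidative coupling of diester bis-enolates to cycloalkane-1,2-dicarboxylates. Ring B closes in a 6-exo-trig mode through a chair in which the forming C8–C9 bond is equatorial on ring A. C9 is set under thermodynamic control by the methoxide treatment, because a 9α ester would be syn-diaxial to the 5α silyloxy group and an 8β ester syn-diaxial to the C10 methyl, which leaves the 9β,8α diequatorial diester; C8 is erased in step 12. The step needs ring closure to beat intermolecular coupling, Claisen condensation and lactonisation, which are held back by high dilution, by the seven-membered ring a Dieckmann closure would require at −78 °C, and by the triethylsilyl ether on the C5 oxygen.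

Step 12
Reactants: 17 the trans-diester decalin
Product: 21 dimethyl 1β,5α-bis(triethylsilyloxy)drim-8-ene-11,12-dioate, via lithium C8 enolate 18 (not isolated), via C8 selenide 19 (not isolated), via selenoxide 20 (not isolated)
Conditions: i-Pr2NLi (1.3 equiv), THF, −78 °C; PhSeBr; then H2O2 (30%), pyridine, CH2Cl2, 0 → 25 °C
Reagents that add atoms: none
Why: α-Selenenylation of the ester enolate followed by selenoxide syn-elimination, in which the selenoxide is expected to leave with the more acidic cis C9–H to give the Δ8 diester; any Δ7 isomer formed by loss of C7–H is the product of step 13 and is carried along.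

Step 13
Reactants: 21 the Δ8 diester
Product: 22 dimethyl 1β,5α-bis(triethylsilyloxy)drim-7-ene-11,12-dioate (9β-ester; 9αH)
Conditions: NaOMe (0.5 equiv), MeOH, 40 °C
Reagents that add atoms: none
Why: Base-mediated double-bond isomerisation under thermodynamic control, in which methoxide moves the strained tetrasubstituted alkene through the dienolate to Δ7 and leaves the C9 ester equatorial on the β face, a 9α ester being syn-diaxial to the 5α silyloxy group.

Step 14
Reactants: 22 the Δ7 diester
Product: 23 1β,5α-bis(triethylsilyloxy)drim-7-ene-11,12-diol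
Conditions: LiAlH4, Et2O, 0 °C; H2O, aq. NaOH
Reagents that add atoms: none
Why: Hydride reduction of both esters by LiAlH4 (1,2-reduction of the conjugated one) gives the two primary alcohols without disturbing C9 or the silyl ethers.

Step 15
Reactants: 23 the bis(silyl ether) diol
Product: 24 drim-7-ene-1β,5α,11,12-tetraol
Conditions: Bu4NF (3 equiv), THF, 40 °C
Reagents that add atoms: none
Why: Fluoride desilylation frees the C1 and C5 hydroxyls only now, when C11 is no longer an ester that the 1β oxygen could attack.

Step 16
Reactants: 24 the tetraol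
Product: 25 11,12-bis(triethylsilyloxy)drim-7-ene-1β,5α-diol
Conditions: Et3SiCl (2.3 equiv), imidazole, CH2Cl2, −20 °C
Reagents that add atoms: chlorotriethylsilane, CC[Si](Cl)(CC)CC
Why: Sterically controlled silylation, in which the two primary hydroxyls react far faster than the neopentyl secondary C1 and the tertiary C5 hydroxyl, masks the 11,12-diol selectively.

Step 17
Reactants: 26 p-coumaric acid
Product: 28 (E)-4-(tert-butyldimethylsilyloxy)cinnamic acid, via bis-silylated coumarate 27 (not isolated)
Conditions: t-BuMe2SiCl (2.5 equiv), imidazole, DMF, 25 °C; then AcOH, THF, H2O, 25 °C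
Reagents that add atoms: tert-butyldimethylsilyl chloride, CC(C)(C)[Si](C)(C)Cl
Why: Exhaustive silylation of phenol and acid followed by mild acidic hydrolysis of the far more labile silyl ester gives the phenol-protected acid with the (E)-alkene untouched.

Step 18
Reactants: 25 the 11,12-bis(silyl ether) diol; 28 (E)-4-(tert-butyldimethylsilyloxy)cinnamic acid
Product: 30 5α-hydroxy-11,12-bis(triethylsilyloxy)drim-7-en-1β-yl (E)-4-(tert-butyldimethylsilyloxy)cinnamate, via mixed anhydride 29 (not isolated)
Conditions: 28, 2,4,6-trichlorobenzoyl chloride, Et3N, THF, 25 °C; then 25, DMAP, toluene, 60 °C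
Reagents that add atoms: none
Why: Yamaguchi esterification, in which DMAP is acylated at the less hindered cinnamoyl carbonyl of the mixed anhydride and the acylpyridinium esterifies the equatorial C1 hydroxyl with retention, the tertiary C5 hydroxyl being too hindered to react.

Step 19
Reactants: 30 the C1 cinnamate
Product: 31 5α-hydroxy-11,12-dioxodrim-7-en-1β-yl (E)-4-(tert-butyldimethylsilyloxy)cinnamate
Conditions: (COCl)2, DMSO, CH2Cl2, −78 → −30 °C; then Et3N, −78 → 0 °C
Reagents that add atoms: none
Why: Swern oxidation applied directly to primary triethylsilyl ethers, in which the chlorosulfonium salt cleaves the primary Si–O bonds and the alkoxysulfonium ylides collapse to both aldehydes at low temperature, should leave the base-sensitive C9 centre, the aryl silyl ether and the tertiary alcohol alone.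

Step 20
Reactants: 31 the silyl-protected dialdehyde
Product: 32 5α-hydroxy-11,12-dioxodrim-7-en-1β-yl (E)-4-hydroxycinnamate (target CNP0323926.1)
Conditions: Bu4NF, AcOH (1:1), THF, 0 °C
Reagents that add atoms: none
Why: Fluoride cleavage of the aryl silyl ether, buffered with acetic acid so that the epimerisable C9 aldehyde and the cinnamate ester survive, releases the phenol and completes the target.

Compound list
1 | 4,4-dimethylcyclohexane-1,3-dione | CC1(C)CCC(=O)CC1=O | starting material
2 | 2,4,4-trimethylcyclohexane-1,3-dione | CC1C(=O)CCC(C)(C)C1=O | intermediate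
3 | allyl methyl carbonate | C=CCOC(=O)OC | starting material
4 | rac-2-allyl-2,4,4-trimethylcyclohexane-1,3-dione | CC1(C)CCC(=O)C(C)(CC=C)C1=O | intermediate
5 | (2S,3R)-2-allyl-3-hydroxy-2,6,6-trimethylcyclohexan-1-one | CC1(C)CC[C@@H](O)[C@](C)(CC=C)C1=O | intermediate
6 | bromoacetyl bromide | BrCC(=O)Br | starting material
7 | (1R,2S)-2-allyl-2,4,4-trimethyl-3-oxocyclohexyl bromoacetate | CC1(C)CC[C@@H](OC(=O)CBr)[C@](C)(CC=C)C1=O | intermediate
8 | diiodosamarium enolate of the C1 acetate (trivalent samarium) | CC1(C)CC[C@@H](OC(=C)O[Sm](I)I)[C@](C)(CC=C)C1=O | intermediate (not isolated)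
9 | 9-allyl-5-hydroxy-6,6,9-trimethyl-2-oxabicyclo[3.3.1]nonan-3-one (lactone bridge on the β face, 5α-OH, 10β-methyl, 10α-allyl) | CC1(C)CC[C@H]2OC(=O)C[C@]1(O)[C@@]2(C)CC=C | intermediate
10 | 9-allyl-6,6,9-trimethyl-2-oxabicyclo[3.3.1]nonane-3,5-diol (lactol, anomer mixture) | CC1(C)CC[C@H]2OC(O)C[C@]1(O)[C@@]2(C)CC=C | intermediate
11 | methyl (triphenylphosphoranylidene)acetate | COC(=O)C=P(c1ccccc1)(c1ccccc1)c1ccccc1 | starting material
12 | methyl (E)-4-[(1R,2S,3R)-2-allyl-1,3-dihydroxy-2,6,6-trimethylcyclohexyl]but-2-enoate | CC1(C)CC[C@@H](O)[C@](C)(CC=C)[C@]1(C/C=C/C(=O)OC)O | intermediate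
13 | methyl (E)-4-[(1R,2S,3R)-2-allyl-2,6,6-trimethyl-1,3-bis(triethylsilyloxy)cyclohexyl]but-2-enoate | CC1(C)CC[C@@H](O[Si](CC)(CC)CC)[C@](C)(CC=C)[C@]1(C/C=C/C(=O)OC)O[Si](CC)(CC)CC | intermediate
14 | methyl 4-[(1R,2S,3R)-2-allyl-2,6,6-trimethyl-1,3-bis(triethylsilyloxy)cyclohexyl]butanoate | CC1(C)CC[C@@H](O[Si](CC)(CC)CC)[C@](C)(CC=C)[C@]1(CCCC(=O)OC)O[Si](CC)(CC)CC | intermediate
15 | methyl 4-[(1R,2S,3R)-2-(2-methoxy-2-oxoethyl)-2,6,6-trimethyl-1,3-bis(triethylsilyloxy)cyclohexyl]butanoate (ring-A diester, key-step precursor) | CC1(C)CC[C@@H](O[Si](CC)(CC)CC)[C@](C)(CC(=O)OC)[C@]1(CCCC(=O)OC)O[Si](CC)(CC)CC | intermediate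
16 | dilithium C8,C9 bis-enolate of 15 | CC1(C)CC[C@@H](O[Si](CC)(CC)CC)[C@](C)(C=C([O-])OC)[C@]1(CCC=C([O-])OC)O[Si](CC)(CC)CC.[Li+].[Li+] | intermediate (not isolated)
17 | dimethyl 1β,5α-bis(triethylsilyloxy)drimane-11,12-dioate (8α- and 9β-esters, trans-diequatorial) | CC1(C)CC[C@@H](O[Si](CC)(CC)CC)[C@]2(C)[C@@H](C(=O)OC)[C@H](C(=O)OC)CC[C@@]12O[Si](CC)(CC)CC | intermediate
18 | lithium C8 enolate of 17 | CC1(C)CC[C@@H](O[Si](CC)(CC)CC)[C@]2(C)[C@@H](C(=O)OC)C(=C([O-])OC)CC[C@@]12O[Si](CC)(CC)CC.[Li+] | intermediate (not isolated)
19 | dimethyl 8α-(phenylselanyl)-1β,5α-bis(triethylsilyloxy)drimane-11,12-dioate | CC1(C)CC[C@@H](O[Si](CC)(CC)CC)[C@]2(C)[C@@H](C(=O)OC)[C@](C(=O)OC)([Se]c3ccccc3)CC[C@@]12O[Si](CC)(CC)CC | intermediate (not isolated)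
20 | selenoxide of 19 | CC1(C)CC[C@@H](O[Si](CC)(CC)CC)[C@]2(C)[C@@H](C(=O)OC)[C@](C(=O)OC)([Se](=O)c3ccccc3)CC[C@@]12O[Si](CC)(CC)CC | intermediate (not isolated)
21 | dimethyl 1β,5α-bis(triethylsilyloxy)drim-8-ene-11,12-dioate | CC1(C)CC[C@@H](O[Si](CC)(CC)CC)[C@]2(C)C(C(=O)OC)=C(C(=O)OC)CC[C@@]12O[Si](CC)(CC)CC | intermediate
22 | dimethyl 1β,5α-bis(triethylsilyloxy)drim-7-ene-11,12-dioate (9β-ester) | CC1(C)CC[C@@H](O[Si](CC)(CC)CC)[C@]2(C)[C@@H](C(=O)OC)C(C(=O)OC)=CC[C@@]12O[Si](CC)(CC)CC | intermediate
23 | 1β,5α-bis(triethylsilyloxy)drim-7-ene-11,12-diol | CC1(C)CC[C@@H](O[Si](CC)(CC)CC)[C@]2(C)[C@@H](CO)C(CO)=CC[C@@]12O[Si](CC)(CC)CC | intermediate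
24 | drim-7-ene-1β,5α,11,12-tetraol | CC1(C)CC[C@@H](O)[C@]2(C)[C@@H](CO)C(CO)=CC[C@@]12O | intermediate
25 | 11,12-bis(triethylsilyloxy)drim-7-ene-1β,5α-diol | CC1(C)CC[C@@H](O)[C@]2(C)[C@@H](CO[Si](CC)(CC)CC)C(CO[Si](CC)(CC)CC)=CC[C@@]12O | intermediate
26 | p-coumaric acid | OC(=O)/C=C/c1ccc(O)cc1 | starting material
27 | tert-butyldimethylsilyl (E)-4-(tert-butyldimethylsilyloxy)cinnamate | CC(C)(C)[Si](C)(C)Oc1ccc(/C=C/C(=O)O[Si](C)(C)C(C)(C)C)cc1 | intermediate (not isolated)
28 | (E)-4-(tert-butyldimethylsilyloxy)cinnamic acid | CC(C)(C)[Si](C)(C)Oc1ccc(/C=C/C(=O)O)cc1 | intermediate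
29 | (E)-4-(tert-butyldimethylsilyloxy)cinnamic 2,4,6-trichlorobenzoic anhydride | CC(C)(C)[Si](C)(C)Oc1ccc(/C=C/C(=O)OC(=O)c2c(Cl)cc(Cl)cc2Cl)cc1 | intermediate (not isolated)
30 | 5α-hydroxy-11,12-bis(triethylsilyloxy)drim-7-en-1β-yl (E)-4-(tert-butyldimethylsilyloxy)cinnamate | CC1(C)CC[C@@H](OC(=O)/C=C/c3ccc(O[Si](C)(C)C(C)(C)C)cc3)[C@]2(C)[C@@H](CO[Si](CC)(CC)CC)C(CO[Si](CC)(CC)CC)=CC[C@@]12O | intermediate
31 | 5α-hydroxy-11,12-dioxodrim-7-en-1β-yl (E)-4-(tert-butyldimethylsilyloxy)cinnamate | CC1(C)CC[C@@H](OC(=O)/C=C/c3ccc(O[Si](C)(C)C(C)(C)C)cc3)[C@]2(C)[C@@H](C=O)C(C=O)=CC[C@@]12O | intermediate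
32 | 5α-hydroxy-11,12-dioxodrim-7-en-1β-yl (E)-4-hydroxycinnamate | CC1(C)CC[C@@H](OC(=O)/C=C/c2ccc(O)cc2)[C@]2(C)[C@@H](C=O)C(C=O)=CC[C@@]12O | target

Total step count: 20. Longest linear sequence: 19 steps (steps 1–16 and 18–20; step 17 prepares the acid 28 from 26).

Steps most likely to fail

Step 11. α-Chlorination of an enolate by CuCl2 or intermolecular coupling may outrun closure of the bond next to quaternary C10. The fallback sets out from 15: the bis-enolate is trapped with Me3SiCl (i-Pr2NLi, THF, −78 °C) as the neutral, isolable bis(trimethylsilyl ketene acetal) of 15 F1. F1 is then oxidised at high dilution with (NH4)2Ce(NO3)6 and NaHCO3 in MeCN at −30 °C, where tetravalent cerium generates the ester radical cation, this adds 6-exo to the second ketene acetal and both silyl groups are lost. Methoxide equilibration as in step 11 brings the route back at 17.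

Step 5. The trivalent samarium aldolate at the doubly neopentyl C5 may revert by retro-aldol cleavage, or the enolate may be protonated before it adds, leaving the C1 acetate. The fallback sets out from 5 and uses a vinylogous Reformatsky reaction on the free hydroxy ketone (Zn, methyl (E)-4-bromobut-2-enoate, THF, 65 °C). The zinc dienolate adds through its γ-carbon, and the product is not an aldol, so it cannot revert in this way. This delivers the complete C6–C12 chain and rejoins the route at 12, so that steps 4, 6 and 7 fall away. Delivery to the β face then rests only on the zinc alkoxide at C1, without a covalent tether, and a C5 epimer would have to be separated.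

Step 12. Transfer of selenium to the crowded tetrasubstituted enolate, or syn-elimination of the hindered selenoxide, may stall. The fallback sets out from 17: both α-protons are removed (i-Pr2NLi 2.5 equiv, HMPA, THF, −78 → −20 °C) and the C8,C9 bis-enolate is oxidised with I2, by iodination at one carbon and loss of iodide from the neighbouring enolate. This known dehydrogenation of vicinal diester dianions gives the Δ8 diester without a selenium intermediate and returns to the route at 21.

Further compounds
F1 | step 11 | bis(trimethylsilyl ketene acetal) of 15 | CC1(C)CC[C@@H](O[Si](CC)(CC)CC)[C@](C)(C=C(OC)O[Si](C)(C)C)[C@]1(CCC=C(OC)O[Si](C)(C)C)O[Si](CC)(CC)CC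
F0 | step 5 | none | none
F0 | step 12 | none | none
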